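The rate constants are made up; the flask was simulated.

Slowness is the first worry when a solid must dissolve before it can react, so this flask is tested for it first.

solid substrate 1.0 M; partner 1.50 M (in portions, 3); free catalyst 0.58 mM; time 2.0 h; the portions of partner follow each other after 6.0 s, the first at the start

    starting material + partner ⇌ target (K1 = 1.2 M⁻¹, k1 = 0.0461 M⁻¹ s⁻¹)
    starting material + partner ⇌ isomer of the product (K2 = 120 M⁻¹, k2 = 0.0166 M⁻¹ s⁻¹)
    target + free catalyst ⇌ isomer of the product + free catalyst, rate k3*[free catalyst]*[target] forward; the back reaction follows from the equilibrium constant (k3 = 119 M⁻¹ s⁻¹)
    solid substrate ⇌ starting material, rate k4*(cs4 - [starting material]) while solid is left; crystals form when [starting material] > cs4 (cs4 = 0.37 M, k4 = 0.0866 s⁻¹)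
    free catalyst → spent catalyst (k5 = 1.23 × 10⁻⁵ s⁻¹)
    free catalyst + target ⇌ idle complex, settled at all times (K6 = 4.92 M⁻¹)

- part of the solid substrate that has turned into other species by 2.0 h (what has only dissolved does not count)
- how much isomer of the product there is at 2.0 h, in percent of the solid substrate charged

- amounts and yields of target count idle complex too
- given per volume of solution although it is solid: solid substrate
- at the start none of the solid substrate is in solution
- what has only dissolved of solid substrate counts as not reacted
- run time (flask): 2.0 h

**Time constants.** Dissolution has a time constant of 11.5 s. A bench rule serves for the reaction: the reagent in surplus is treated as fixed, which makes the last stretch pseudo-first-order in the substrate. In this flask the concentration that sets the order is the surplus of partner, its charge minus the solid charge, 0.500 M. With the two forward rate constants added, the time constant is 31.9 s. The run is far longer than that, 226 such times, so this reckoning looks for a balance and not for a rate.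

**Holding ratio.** The two equilibrium constants of the additions sum to 121 M⁻¹. Multiplied by the surplus, they give 60.6. This product, the equilibrium sum times the concentration of the reagent in surplus, is the holding ratio: bound material per unit of the other reagent left free. It puts the conversion at 98.4 %. The isomer takes 99.0 % of that, which makes 97.4 %.

**The border.** The rule stops where the reckoned free starting material passes the solubility, for then crystals stay. In this flask it reckons to 0.0162 M, less than the solubility of 0.37 M, so the rule stands.

**Forecast.** The forecast gives 98.4 % and 97.4 %, holding that “the flask reaches full equilibrium well before 2 h”.

**Result.** This flask gives 98.4 % converted and 97.4 % as isomer. The largest change of the share of a substrate, an intermediate or a product over the second half of the time is 0 percentage points. The holding ratio puts free starting material at 1.62 % of the charge, and the flask holds 1.57 % at 2.00 h.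

**Second flask.** The neighbour with 0.60 M of partner has the substrate in surplus. Its substrate beyond the partner, 0.400 M, is more than the solubility, so crystals stay and dissolved starting material is the reagent held. The holding ratio becomes 44.8, which leaves 2.18 % of the partner free. The neighbour ends with 2.2 % of its partner, 4.31 % as solid and 37.0 % as starting material.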